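**Retrosynthetic overview**

1. Pakyonol 18 comes from the macrocyclic (E)-stilbene benzyl ether 17 by one hydrogenation, which saturates the ring A–ring D alkene and frees the ring C phenol.
2. 17 comes from the open-chain dibromide 13 and (E)-1,2-bis(tributylstannyl)ethene 14 by a double Stille coupling. The feature used is the CH2–CH2 bridge between C-4 of ring A (para to OMe, meta to the ether oxygen) and C-3 of ring D (meta to its ether oxygen): it is a symmetrical two-carbon unit between two arene carbons, so both aryl–C bonds are cut and the bridge is inserted whole, with no orientation problem.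
3. 13 comes from phosphonium salt 10 (rings A and B) and aldehyde 4 (rings C and D) by Wittig olefination, then diimide reduction, which keeps both C–Br bonds.
4. 10 comes from 5 and 6 (SNAr, reduction, PPh3·HBr); 4 comes from 1 and 3 (benzylation, SNAr).
5. Rings A to D are all purchased; the 20-membered macrocycle is the only ring made, in step 8.

Key step: step 8

Remark on ring names: ring A carries the methoxy group, ring B is the para-linked ring, ring C carries the hydroxy (benzyloxy) group, ring D is the meta-linked ring.
Remark on the chemistry: the Wittig product 12 is assumed to form as an E/Z mixture and is carried on as such, since both isomers give the same bibenzyl in step 7.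

**Route**

Step 1
Reactants: 1 4-fluoro-3-hydroxybenzaldehyde
Product: 2 3-(benzyloxy)-4-fluorobenzaldehyde
Conditions: BnBr, K2CO3, DMF, rt
Reagents that add atoms: benzyl bromide, BrCc1ccccc1
Why: Williamson ether synthesis; the phenoxide should be benzylated at room temperature much faster than it can attack the activated fluoride of a second molecule, and capping it removes the anionic donor that would block the later SNAr.

Step 2
Reactants: 2 3-(benzyloxy)-4-fluorobenzaldehyde; 3 3-bromophenol
Product: 4 3-(benzyloxy)-4-(3-bromophenoxy)benzaldehyde
Conditions: K2CO3, DMF, 140 °C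
Reagents that add atoms: none
Why: SNAr (addition–elimination); the fluoride para to the formyl group should be displaced by the phenoxide through a Meisenheimer adduct stabilised by the aldehyde, while the unactivated C–Br bond of the nucleophile stays intact.

Step 3
Reactants: 5 5-bromo-2-methoxyphenol; 6 4-fluorobenzaldehyde
Product: 7 4-(5-bromo-2-methoxyphenoxy)benzaldehyde
Conditions: K2CO3, DMF, 120 °C
Reagents that add atoms: none
Why: SNAr of a guaiacol-type phenoxide on 4-fluorobenzaldehyde, a standard diaryl ether synthesis in which the para formyl group activates the fluoride and the aryl bromide is a spectator.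

Step 4
Reactants: 7 4-(5-bromo-2-methoxyphenoxy)benzaldehyde
Product: 8 [4-(5-bromo-2-methoxyphenoxy)phenyl]methanol
Conditions: NaBH4, MeOH/THF, 0 °C to rt
Reagents that add atoms: none
Why: Hydride reduction of an aryl aldehyde with NaBH4, which leaves the aryl bromide and both ethers untouched.

Step 5
Reactants: 8 [4-(5-bromo-2-methoxyphenoxy)phenyl]methanol
Product: 10 {[4-(5-bromo-2-methoxyphenoxy)phenyl]methyl}triphenylphosphonium bromide, via benzylic bromide 9 (not isolated)
Conditions: PPh3·HBr, MeCN, reflux
Reagents that add atoms: triphenylphosphine hydrobromide, [Br-].c1ccc(cc1)[PH+](c1ccccc1)c1ccccc1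
Why: Direct conversion of a benzylic alcohol into its phosphonium salt; HBr should turn the para-aryloxy-activated alcohol into the benzylic bromide, which is quaternised in the same flask by triphenylphosphine (SN2), with water as the only by-product.

Step 6
Reactants: 10 {[4-(5-bromo-2-methoxyphenoxy)phenyl]methyl}triphenylphosphonium bromide; 4 3-(benzyloxy)-4-(3-bromophenoxy)benzaldehyde
Product: 12 4-bromo-2-(4-{2-[3-(benzyloxy)-4-(3-bromophenoxy)phenyl]ethenyl}phenoxy)-1-methoxybenzene (E/Z mixture), via benzylidene ylide 11 (not isolated)
Conditions: KOt-Bu, THF, 0 °C; then 4, 0 °C to rt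
Reagents that add atoms: none
Why: Wittig olefination of a non-enolisable aryl aldehyde with a semi-stabilised benzylic ylide, expected to give an E/Z mixture that needs no separation; KOt-Bu is chosen because it cannot undergo halogen–metal exchange with the aryl bromides.

Step 7
Reactants: 12 4-bromo-2-(4-{2-[3-(benzyloxy)-4-(3-bromophenoxy)phenyl]ethenyl}phenoxy)-1-methoxybenzene (E/Z mixture)
Product: 13 4-bromo-2-(4-{2-[3-(benzyloxy)-4-(3-bromophenoxy)phenyl]ethyl}phenoxy)-1-methoxybenzene
Conditions: TsNHNH2 (excess, in portions), NaOAc, DME/H2O, reflux
Reagents that add atoms: none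
Why: Diimide reduction; diimide generated from p-toluenesulfonyl hydrazide should deliver H2 to the alkene through a concerted cyclic transition state and cannot cleave the two C–Br bonds or the benzyl ether, which hydrogenation over palladium would.

Step 8
Reactants: 13 4-bromo-2-(4-{2-[3-(benzyloxy)-4-(3-bromophenoxy)phenyl]ethyl}phenoxy)-1-methoxybenzene; 14 (E)-1,2-bis(tributylstannyl)ethene
Product: 17 macrocyclic (E)-stilbene benzyl ether (O-benzyl-dehydropakyonol), via ring D vinylstannane 15 (not isolated), via ring A vinylstannane 16 (not isolated)
Conditions: Pd2(dba)3 (10 mol%), P(t-Bu)3·HBF4 (40 mol%), CsF, 1,4-dioxane, 90 °C; 13 and 14 (1:1) added together by syringe pump, final concentration about 1 mM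
Reagents that add atoms: (E)-1,2-bis(tributylstannyl)ethene (14), CCCC[Sn](CCCC)(CCCC)/C=C/[Sn](CCCC)(CCCC)CCCC
Why: Zerovalent palladium carrying P(t-Bu)3 inserts into an aryl C–Br bond, the fluoride-activated vinylstannane transmetalates with retention of alkene geometry and reductive elimination forms the aryl–CH bond; the first such cycle is intermolecular and gives the β-stannylstyrene 15 (or its isomer 16), the second is intramolecular. The closest known reactions are the double Stille stitching macrocyclisation of bis(vinyl iodides) with this distannane and the twofold Stille coupling of aryl dibromides with it to give stilbenes, so the step is a Stille coupling used twice. The 20-membered ring is closed end to end by the second coupling, the arylpalladium bromide at one terminus capturing the vinyl–tin bond at the other, which the meta,meta-stilbene geometry and the flexible saturated ring B–ring C half should allow without strain. No stereocentre is formed; the E geometry of the linchpin is carried into 17 and is removed in step 9 in any case. The selectivity needed is ring closure over chain growth with one linchpin per dibromide, secured by slow equimolar addition of 13 and 14 into hot dilute catalyst, by the symmetry of 14 (either bromide may react first and both intermediates give 17) and by the active phosphine, which keeps oxidative addition at the electron-rich ring A bromide from lagging behind; the benzyl and aryl ethers are inert.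

Step 9
Reactants: 17 macrocyclic (E)-stilbene benzyl ether
Product: 18 pakyonol
Conditions: H2 (1 atm), 10% Pd/C, EtOAc/EtOH, rt (17 first freed of tin residues over KF/silica)
Reagents that add atoms: none
Why: Heterogeneous catalytic hydrogenation; one operation should saturate the stilbene and cleave the benzyl ether by hydrogenolysis, while the diaryl ethers and the methyl ether are stable.

**Compound list**

1 | 4-fluoro-3-hydroxybenzaldehyde | O=Cc1ccc(F)c(O)c1 | starting material
2 | 3-(benzyloxy)-4-fluorobenzaldehyde | O=Cc1ccc(F)c(OCc2ccccc2)c1 | intermediate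
3 | 3-bromophenol | Oc1cccc(Br)c1 | starting material
4 | 3-(benzyloxy)-4-(3-bromophenoxy)benzaldehyde | O=Cc1ccc(Oc2cccc(Br)c2)c(OCc2ccccc2)c1 | intermediate
5 | 5-bromo-2-methoxyphenol | COc1ccc(Br)cc1O | starting material
6 | 4-fluorobenzaldehyde | O=Cc1ccc(F)cc1 | starting material
7 | 4-(5-bromo-2-methoxyphenoxy)benzaldehyde | COc1ccc(Br)cc1Oc1ccc(C=O)cc1 | intermediate
8 | [4-(5-bromo-2-methoxyphenoxy)phenyl]methanol | COc1ccc(Br)cc1Oc1ccc(CO)cc1 | intermediate
9 | 4-bromo-2-[4-(bromomethyl)phenoxy]-1-methoxybenzene (benzylic bromide, formed in the flask) | COc1ccc(Br)cc1Oc1ccc(CBr)cc1 | intermediate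
10 | {[4-(5-bromo-2-methoxyphenoxy)phenyl]methyl}triphenylphosphonium bromide | COc1ccc(Br)cc1Oc1ccc(C[P+](c2ccccc2)(c2ccccc2)c2ccccc2)cc1.[Br-] | intermediate
11 | {[4-(5-bromo-2-methoxyphenoxy)phenyl]methylidene}triphenylphosphorane (benzylidene ylide, formed in the flask) | COc1ccc(Br)cc1Oc1ccc(C=P(c2ccccc2)(c2ccccc2)c2ccccc2)cc1 | intermediate
12 | 4-bromo-2-(4-{2-[3-(benzyloxy)-4-(3-bromophenoxy)phenyl]ethenyl}phenoxy)-1-methoxybenzene, E/Z mixture (alkene geometry left open in the SMILES) | COc1ccc(Br)cc1Oc1ccc(C=Cc2ccc(Oc3cccc(Br)c3)c(OCc3ccccc3)c2)cc1 | intermediate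
13 | 4-bromo-2-(4-{2-[3-(benzyloxy)-4-(3-bromophenoxy)phenyl]ethyl}phenoxy)-1-methoxybenzene (open-chain dibromide, bromine on rings A and D) | COc1ccc(Br)cc1Oc1ccc(CCc2ccc(Oc3cccc(Br)c3)c(OCc3ccccc3)c2)cc1 | intermediate
14 | (E)-1,2-bis(tributylstannyl)ethene | CCCC[Sn](CCCC)(CCCC)/C=C/[Sn](CCCC)(CCCC)CCCC | starting material
15 | ring D vinylstannane: 13 with the ring D bromine replaced by (E)-2-(tributylstannyl)ethenyl, ring A bromine kept (formed in the flask) | COc1ccc(Br)cc1Oc1ccc(CCc2ccc(Oc3cccc(/C=C/[Sn](CCCC)(CCCC)CCCC)c3)c(OCc3ccccc3)c2)cc1 | intermediate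
16 | ring A vinylstannane: 13 with the ring A bromine replaced by (E)-2-(tributylstannyl)ethenyl, ring D bromine kept (formed in the flask) | COc1ccc(/C=C/[Sn](CCCC)(CCCC)CCCC)cc1Oc1ccc(CCc2ccc(Oc3cccc(Br)c3)c(OCc3ccccc3)c2)cc1 | intermediate
17 | macrocyclic (E)-stilbene across rings D and A, ring C oxygen benzylated (O-benzyl-dehydropakyonol) | COc1ccc2cc1Oc1ccc(cc1)CCc1ccc(c(OCc3ccccc3)c1)Oc1cccc(c1)/C=C/2 | intermediate
18 | pakyonol | COc1ccc2cc1Oc1ccc(cc1)CCc1ccc(c(O)c1)Oc1cccc(c1)CC2 | target

**Step count**

Total: 9 steps. Longest linear sequence: 7 steps (steps 3, 4, 5, 6, 7, 8, 9, from 5 and 6 to 18).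

**Steps most likely to fail**

1. Step 8. The mono-coupled vinylstannane may couple with a second molecule of dibromide faster than it closes the ring, giving chain growth, and the vinyl–tin bond may be lost by protodestannylation before closure. The fallback sets out from 13 and comes back at 17. Twofold Stille vinylation of 13 with tributyl(vinyl)stannane (Pd(PPh3)4, toluene, 100 °C) should give the bis-styrene 4-ethenyl-2-(4-{2-[3-(benzyloxy)-4-(3-ethenylphenoxy)phenyl]ethyl}phenoxy)-1-methoxybenzene F1. Ring-closing metathesis of F1 with second-generation Grubbs catalyst in dilute toluene, with loss of ethene, should then close the same ring A–ring D bridge to give 17. Any (Z)-isomer of 17, F2, formed alongside is hydrogenated to 18 in step 9 as well.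

2. Step 2. Substitution may be slow at the C–F carbon, which carries an ortho benzyloxy donor, and the aldehyde may degrade at the temperature needed. The fallback sets out from 3 and comes back at 4. Commercial 3-hydroxy-4-iodobenzaldehyde F3 is benzylated (BnBr, K2CO3, DMF) to 3-(benzyloxy)-4-iodobenzaldehyde F4. F4 is then joined to 3 by a copper-catalysed Ullmann ether synthesis (CuI, picolinic acid, K3PO4, DMSO, 90 °C), in which the C–I bond should react in preference to the C–Br bond of 3.

3. Step 7. The reduction may stall, because diimide disproportionates faster than it reduces the conjugated (E)-stilbene, leaving alkene that is hard to separate from the bibenzyl. The fallback sets out from 12 and comes back at 13. Hydrogen transfer from diimide is replaced by rhodium-catalysed addition of H2 (RhCl(PPh3)3, H2 4 atm, benzene/EtOH, 50 °C), a homogeneous hydrogenation that leaves aryl bromides and benzyl ethers alone. No compound outside the list is made (F0).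

**Further compounds**

F1 | step 8 | 4-ethenyl-2-(4-{2-[3-(benzyloxy)-4-(3-ethenylphenoxy)phenyl]ethyl}phenoxy)-1-methoxybenzene | COc1ccc(C=C)cc1Oc1ccc(CCc2ccc(Oc3cccc(C=C)c3)c(OCc3ccccc3)c2)cc1
F2 | step 8 | macrocyclic (Z)-stilbene across rings D and A, ring C oxygen benzylated | COc1ccc2cc1Oc1ccc(cc1)CCc1ccc(c(OCc3ccccc3)c1)Oc1cccc(c1)/C=C\2
F3 | step 2 | 3-hydroxy-4-iodobenzaldehyde | O=Cc1ccc(I)c(O)c1
F4 | step 2 | 3-(benzyloxy)-4-iodobenzaldehyde | O=Cc1ccc(I)c(OCc2ccccc2)c1
F0 | step 7 | none | none
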